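# Chermebilaene B: synthesis proposal through a gold-catalysed alkynoic acid cascade

## Analysis of the target

- **Ring system.** Chermebilaene B (36) has a cyclohexane (ring A: C2, C3, C5, C6, C11, C18) with a spiro δ-lactone at C11 (ring B). At C18 ring A is joined, through O34 and C19, to a cage of four rings (C, D, E, F).
- **Cage carbons.** C31 is an orthoester carbon (O30, O32, O34) common to rings C, D and E. C28 is a methyl-bearing ketal carbon whose oxygens are the ester oxygen O27 of γ-lactone F and the orthoester oxygen O30.
- **Stereocentres.** There are eleven. On ring A the C2 methyl, the C3 hydroxyl, the C6 hydroxyisopropyl group, C17 (on C11) and O34 (on C18) lie on one face; C12 and C19 lie on the other. On ring D the C20 methyl, the C22 methyl, the C25 carboxyl carbon and C28 are all cis, with C19 on the opposite face. C28 and C31 are then fixed by the geometry of the cage.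
- **Sensitive groups.** The orthoester, the acylated ketal at C28, the two lactones (ring B is enolisable and unhindered) and the tertiary alcohol.
- **What makes it hard.** C11, C18 and C20 are fully substituted and close together. The C2 methyl is axial and sits next to a carbon that must come from a carbonyl, so it is the less stable epimer. The all-cis ring D is also the less stable arrangement at C24. The hydroxy δ-lactone needed before cage closure is the less stable acyl-transfer isomer of a spiro γ-lactone.
- **Feature the strategy rests on.** C28 carries two oxygens and a methyl, which is the oxidation pattern of the internal carbon of an ethynyl group on C33. O30 can be the carbonyl oxygen of a ring D lactone at C31. Rings F, E and C can therefore be closed last, by isomerisation of a hydroxy δ-lactone alkynoic acid.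

## Retrosynthetic reasoning

**36 from 35.** The silyl ethers on O4 and O10 are removed last. They keep both alcohols out of the cationic cascade and out of every earlier silylation and acylation.

**35 from 31 (key disconnection).** The bonds C28–O27, C28–O30 and C31–O34 are cut. All three are C–O bonds at acetal-level carbons, so cutting them changes no oxidation state: C28 becomes the internal carbon of an ethynyl group on C33, C25 a free acid, C31 the carbonyl of δ-lactone D and O34 the tertiary C18 hydroxyl. Three rings and two stereocentres are gained in the forward direction. The forward reaction must deliver two Markovnikov oxygen additions at C28 and capture of the C31 cation by O34.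

**31 from 30.** With a free C18 hydroxyl γ to the C31 carbonyl, 31 can slip to the spiro γ-lactone. O34 is therefore carried as a trimethylsilyl ether and the alkyne as its C-silyl derivative, and both are released by buffered desilylation in the step before the cascade.

**30 from 28, 27, and 24 with 25.** The C31–O32 bond of ring D is cut back to hydroxy diacid 28; the forward step is dehydrative lactonisation through the cyclic anhydride. The C24–C33 bond is cut by an aldol disconnection to imide 24 and aldehyde 25. C24 is the only position that soft enolisation of an imide can reach (lactone B is spared), and the aldol sets C24 and C33 together. The imide is cleaved (27 to 28) before ring D is closed, so that no activated C25 carbonyl ever faces a β-acyloxy group at C33.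

**24 from 22.** The two carboxyls C25 and C31 are told apart by opening the six-membered anhydride 23 at the unhindered C25.

**22 from 19.** The C31–O34 bond of the spiro γ-lactone in 19 is cut in the forward sense (acyl–oxygen cleavage with capping of O34). The γ-lactone is wanted for stereocontrol at C20 but must not survive. As a carboxylate, C31 cannot re-acylate O34.

**19 from 16 and 17.** The C20–C22 bond is cut (Michael disconnection). The quaternary C20 is made on a rigid spirolactone enolate that already carries the C21 methyl, and C22 is set in the same step.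

**16 from 13 and 14.** The C18–C19 bond and the O34–C31 acyl bond are cut (allylation of the ketone with lactonisation). This brings in C19, C20, C21 and C31 in one step and sets C18.

**13 from 11, 10 and 9.** The C2–H bond and the C18 carbonyl are traced back to the syn epoxy alcohol 11 (1,2-hydride shift). This is the one disconnection that gives the axial C2 methyl cis to O4 under kinetic control. Epoxide 11 comes from allylic alcohol 10, and 10 from enone 9.

**9 from 7, from 5 and 6, from 3 and 4, from 2, from 1.** Ring B is cut at O16–C14 and C11–C12: lactonisation of a C17 alcohol, and Michael addition of the formyl ketone 5 to 6. The formyl carbon C17 comes from 4, the tertiary oxygen O10 from hydration of 1.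

## Alternatives that were turned down

**Alternative 1:** 
- *Disconnection:* C11–C18, so that ring A is closed last between two carbons that both become quaternary.
- *Forward key step:* an iron hydride (from an iron acetylacetonate and a silane) transfers a hydrogen atom to C12 of a C11=C12 dihydropyranone. The tertiary C11 radical adds 6-endo to C18 of a C2=C18 ylidene lactone conjugated to a C3 ketone, giving the bis-spirolactone ketone A1.
- *For it:* a radical joins two fully substituted carbons with little sensitivity to steric bulk, rings B and C exist before ring A, and the route is convergent. On making the C11–C18 bond directly it is stronger than the chosen route, which builds C11 by two enolate reactions next to the bulky C6 side chain.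
- *Against it:* C11 and C18 form together in an early transition state with nothing that tells the faces apart. The C2 methyl would then be set by reduction and protonation next to the C3 carbonyl, which favours the equatorial (wrong) epimer. The C3 ketone still needs reduction. A1 already holds ring C as the stable spiro γ-lactone, and its side chain ends at a C22 propargyl unit, so C25, the C33 oxygen and C28 are still missing.
- *Comparison:* the chosen route gives up the bold bond for stereocentres that are each set by a named control element, and a last step that closes three rings.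

**Alternative 2:** 
- *Disconnection:* C18–O34, with the oxygen delivered from a β-lactone (C31–O34–C19–C20).
- *Forward key step:* a magnesium halide Lewis acid ionises C19–O34; the C18 hydrogen shifts to C19 while the carboxylate oxygen moves to C18, and the four-membered ring expands to the spiro γ-lactone A2.
- *For it:* this dyotropic ring expansion is stereospecific (migrating hydrogen anti to the leaving oxygen). It makes the C18–O bond without adding a nucleophile to a ketone flanked by C11. C18 is never a carbonyl, so the C2 methyl is not exposed to epimerisation; on this point it is stronger than the chosen route.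
- *Against it:* positive charge develops at C18 next to the quaternary C11, which invites migration of C12 or C17 and elimination. The C18–H stereocentre must be set beforehand, and the β-lactone needs C19 and C20 fixed by an aldol–lactonisation at a neopentyl aldehyde. Like A1, A2 is the spiro γ-lactone with the short propargyl side chain.
- *Comparison:* the chosen route pays with a hindered ketone addition, but that addition is steered to the right face by the two axial α-substituents.

**Alternative 3:** 
- *Disconnection:* C20–C22 and C31–O32 together, so that ring D is born at the orthoester oxidation level.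
- *Forward key step:* the cyclic silyl ketene acetal of spirolactone ring C (C20=C31) adds, with inverse electron demand, across the oxadiene O32=C33–C24=C22 of an ethylidene keto ester, giving the silyl orthoester A3.
- *For it:* the quaternary C20 and the orthoester carbon are made in one convergent step. In bonds formed per step it is at least as strong as the chosen key step.
- *Against it:* a tetrasubstituted ketene acetal is a hindered 2π partner. Facial and endo/exo selectivity decide C20, C22 and C31 at once without a tether. A3 still has C24=C33 as an enol ether double bond, so two stereocentres of the all-cis array must be set afterwards by cis reduction of a tetrasubstituted, electron-rich alkene. The silyl orthoester is labile to the acid that the later exchange at C28 would need.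
- *Comparison:* the chosen strategy sets C22, C24 and C33 before the cage exists and uses cage closure only for C28 and C31, which geometry fixes.

Key step: step 17

Remark on the chemistry (assumption): with the carvone carbonyl mapped onto C18, C6 of the target corresponds to C5 of (R)-(−)-carvone, so this enantiomer is the starting material; atom numbers are those of the heavy atoms in the order of the target SMILES.

## Route

Step 1
Reactants: 1 (R)-(−)-carvone
Product: 2 hydroxy enone (5R)-5-(2-hydroxypropan-2-yl)-2-methylcyclohex-2-en-1-one
Conditions: Co(acac)2 (20 mol%), PhSiH3, O2 (1 atm), THF, rt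
Reagents that add atoms: dioxygen, O=O
Why: Mukaiyama hydration: the cobalt hydride gives a hydrogen atom to the electron-rich 1,1-disubstituted alkene and not to the electron-poor enone alkene, and the tertiary radical is trapped by O2 to give the Markovnikov alcohol (C7–O10); the C6 stereocentre is not touched.

Step 2
Reactants: 2 hydroxy enone
Product: 3 triethylsilyl ether (5R)-2-methyl-5-[2-(triethylsilyloxy)propan-2-yl]cyclohex-2-en-1-one
Conditions: TESOTf, 2,6-lutidine, CH2Cl2, −78 → 0 °C
Reagents that add atoms: triethylsilyl triflate, CC[Si](CC)(CC)OS(=O)(=O)C(F)(F)F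
Why: Silylation of a tertiary alcohol with a silyl triflate and a hindered pyridine base; the ether shields O10 in all later base, hydride and silyl triflate steps.

Step 3
Reactants: 3 triethylsilyl ether; 4 2,2,2-trifluoroethyl formate
Product: 5 hydroxymethylene ketone (enol form of the C11 formyl ketone)
Conditions: LDA, THF, −78 °C; then 4, −78 °C
Reagents that add atoms: none
Why: Kinetic deprotonation of the cross-conjugated enone takes place at the α′ methylene (C11), and the enolate is C-formylated by the activated formate (Claisen condensation); the product rests as the chelated enol, so no C11 stereocentre is at issue yet.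

Step 4
Reactants: 5 hydroxymethylene ketone; 6 methyl acrylate
Product: 7 keto aldehyde ester (C11 quaternary; formyl cis and ester chain trans to the C6 side chain)
Conditions: DBU (10 mol%), MeCN, 0 °C → rt
Reagents that add atoms: none
Why: Michael addition of the doubly stabilised β-keto aldehyde enolate creates the quaternary C11; in the planar dienolate A(1,2) strain pushes the bulky C6 side chain pseudo-axial, so the acrylate adds to the opposite face, which puts C12 trans and the formyl carbon C17 cis to C7.

Step 5
Reactants: 7 keto aldehyde ester
Product: 9 enone spirolactone (ring A enone with ring B), via hydroxy ester 8 (not isolated)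
Conditions: NaBH(OAc)3, AcOH, THF, rt; then PPTS (cat.), PhMe, 60 °C
Reagents that add atoms: none
Why: NaBH(OAc)3 reduces aldehydes and not ketones, so only the C17 formyl group is reduced, in an acidic medium that allows neither retro-Claisen nor retro-aldol cleavage; the δ-hydroxy ester then closes to ring B under mild acid, helped by the Thorpe–Ingold effect of C11.

Step 6
Reactants: 9 enone spirolactone
Product: 10 allylic alcohol (C18 hydroxyl cis to C17 and to the C6 side chain)
Conditions: NaBH4, CeCl3·7H2O, MeOH, −78 °C
Reagents that add atoms: none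
Why: Luche reduction gives 1,2-reduction of the enone and spares the lactone; hydride adds to C18 anti to the pseudo-axial C17 on the neighbouring quaternary carbon (axial attack, as in the reduction of carvone to cis-carveol), so the hydroxyl is cis to C17 and C7.

Step 7
Reactants: 10 allylic alcohol
Product: 11 syn epoxy alcohol (C2–C3 epoxide on the face of the C18 hydroxyl)
Conditions: VO(acac)2 (5 mol%), t-BuOOH, CH2Cl2, 0 °C → rt
Reagents that add atoms: tert-butyl hydroperoxide, CC(C)(C)OO
Why: Vanadium-catalysed hydroxyl-directed epoxidation of a cyclic allylic alcohol delivers oxygen to the face of the C18 hydroxyl; this sets the C3–O bond of the target (cis to the C6 side chain) and places the C18 hydrogen anti to the C2–O bond.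

Step 8
Reactants: 11 syn epoxy alcohol
Product: 13 ring A/B ketone (C3 silyloxy and axial C2 methyl cis to the C6 side chain), via epoxy silyl ether 12 (not isolated)
Conditions: TBSOTf (2.5 equiv), i-Pr2NEt, CH2Cl2, −78 → −40 °C
Reagents that add atoms: tert-butyldimethylsilyl triflate, CC(C)(C)[Si](C)(C)OS(=O)(=O)C(F)(F)F
Why: Non-aldol aldol rearrangement (semipinacol 1,2-hydride shift of a 2,3-epoxy silyl ether): the silyl triflate silylates O34 and activates the epoxide, the tertiary C2–O bond ionises and the antiperiplanar C18 hydrogen moves to C2 with inversion. This gives the C18 ketone, the C3 silyl ether with retained configuration and the C2 methyl cis to O4; the less stable axial C2 epimer is formed under kinetic control and is not exposed to base afterwards.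

Step 9
Reactants: 13 ring A/B ketone; 14 ethyl 2-(bromomethyl)acrylate
Product: 16 spiro α-methylene γ-lactone (ring C as lactone; O34 equatorial and C19 axial on ring A), via hydroxy acrylate 15 (not isolated)
Conditions: Zn dust (activated), THF, 45 °C
Reagents that add atoms: none
Why: Zinc Barbier allylation with lactonisation (Dreiding–Schmidt methylene lactone synthesis): the allylzinc reagent attacks the C18 carbonyl from the axial direction, opposite to the two axial α-substituents (C1 methyl and C17), so C19 becomes axial and O34 equatorial as in the target; the zinc alkoxide then closes the spiro γ-lactone on the ester.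

Step 10
Reactants: 16 spiro α-methylene γ-lactone; 17 methyl (E)-crotonate
Product: 19 spirolactone methyl ester (Michael adduct; C20 and C22 as in the target), via lithium lactone enolate 18 (not isolated)
Conditions: LiBH(s-Bu)3 (1.05 equiv), THF, −78 °C; then 17, −78 → −40 °C; aq. NH4Cl
Reagents that add atoms: none
Why: Conjugate hydride reduction makes the lactone enolate regiospecifically without base, so C13 of lactone B is not touched, and its Michael addition forms C20–C22. The enolate is attacked on the face flanked by the equatorial hydrogen of C2 and not on the face shielded by C12 of ring B, which sets C20. A closed lithium-bridged transition state, with the ester arm on the side of the enolate oxygen and the β-methyl of the (E)-crotonate anti to C31, gives the C22 configuration of the target.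

Step 11
Reactants: 19 spirolactone methyl ester
Product: 22 diacid with C18 trimethylsilyl ether (lactone B closed), via pentapotassium salt 20 (not isolated), via persilylated triacid 21 (not isolated)
Conditions: KOSiMe3 (6 equiv), THF, 50 °C; then TMSCl, 0 °C; aq. citric acid (pH 4)
Reagents that add atoms: potassium trimethylsilanolate, C[Si](C)(C)[O-].[K+]; chlorotrimethylsilane, C[Si](C)(C)Cl
Why: KOSiMe3 is an anhydrous hydroxide equivalent that cleaves the methyl ester and both lactones by acyl–oxygen attack; as a carboxylate C31 cannot re-acylate O34, which is then silylated. On mildly acidic work-up the silyl esters and the primary C17 silyl ether are hydrolysed, the δ-hydroxy acid recloses to lactone B, and the hindered tertiary C18 silyl ether should stay.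

Step 12
Reactants: 22 diacid with C18 trimethylsilyl ether
Product: 24 N-acyl oxazolidinone acid (imide at C25 and free acid at C31), via glutaric anhydride 23 (not isolated)
Conditions: DCC, CH2Cl2, 0 °C → rt; then oxazolidin-2-one, LiCl, Et3N, THF, rt
Reagents that add atoms: oxazolidin-2-one, O=C1NCCO1
Why: Carbodiimide dehydration turns the 1,5-diacid into the six-membered anhydride, which the oxazolidinone opens at the unhindered C25 carbonyl and not at C31 next to the quaternary C20; C24 thus becomes the only centre that soft enolisation can reach.

Step 13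
Reactants: 24 N-acyl oxazolidinone acid; 25 3-(trimethylsilyl)propynal
Product: 27 anti aldol hydroxy imide acid (C24 and C33 as in the target), via bis-silyl aldol adduct 26 (not isolated)
Conditions: MgCl2 (20 mol%), Et3N, TMSCl, EtOAc, rt; then citric acid, MeOH, 0 °C
Reagents that add atoms: none
Why: Magnesium-halide-catalysed anti-aldol of an N-acyl oxazolidinone (soft enolisation, silyl trapping of the aldolate) with a non-enolisable ynal: the chelated (Z)-enolate gives the anti adduct, which sets C33 relative to C24. The aldehyde adds to the enolate face anti to the quaternary C20, with the C22 hydrogen eclipsing the enolate (A(1,3) strain), which makes C25 and C23 cis on the later ring D; lactone B is not enolised under these conditions.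

Step 14
Reactants: 27 anti aldol hydroxy imide acid
Product: 28 hydroxy diacid (C25 and C31 acids and C33 hydroxyl)
Conditions: LiOH, H2O2, THF/H2O, 0 °C; Na2SO3; 1 M HCl to pH 3, 0 °C
Reagents that add atoms: hydrogen peroxide (as LiOOH), OO
Why: Lithium hydroperoxide attacks the exocyclic imide carbonyl and frees the C25 acid at 0 °C without retro-aldol cleavage; the C31 carboxylate and the hindered silyl ether are inert. Any opening of lactone B is healed on acidic work-up, and any loss of the alkynyl silyl group is of no consequence for step 16.

Step 15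
Reactants: 28 hydroxy diacid
Product: 30 δ-lactone acid with C18 trimethylsilyl ether and C-silyl alkyne (ring D closed), via hydroxy anhydride 29 (not isolated)
Conditions: DCC, CH2Cl2, 0 °C → rt
Reagents that add atoms: none
Why: Dehydration of the 1,5-diacid gives the cyclic anhydride, which the C33 hydroxyl opens at C31 through a six-membered transition state (attack at C25 would give a β-lactone); ring D is closed while O34 is still silylated, so the γ-lactone cannot form.

Step 16
Reactants: 30 δ-lactone acid with C18 trimethylsilyl ether and C-silyl alkyne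
Product: 31 hydroxy δ-lactone alkynoic acid (precursor of the cascade)
Conditions: TBAF, AcOH (1:1), THF, −20 → 0 °C
Reagents that add atoms: none
Why: Buffered fluoride removes the alkynyl and the tertiary trimethylsilyl groups much faster than the triethylsilyl and tert-butyldimethylsilyl ethers; the acetic acid buffer keeps the freed C18 hydroxyl from acyl transfer to the γ-lactone, and the product is used at once.

Step 17
Reactants: 31 hydroxy δ-lactone alkynoic acid
Product: 35 bis-silyl chermebilaene B, via enol lactone 32 (not isolated), via acyloxycarbenium triflimide 33 (not isolated), via dioxycarbenium triflimide 34 (not isolated)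
Conditions: Ph3PAuNTf2 (5 mol%), 4 Å MS, CH2Cl2, rt
Reagents that add atoms: none
Why: Proposed new method: cationic monovalent gold activates the terminal alkyne and the C25 acid adds anti to C28 (5-exo-dig, ring F) to give, after protodeauration, the exocyclic enol lactone 32, which is the known gold-catalysed cycloisomerisation of 4-alkynoic acids. Protonation of 32 at C29 by the HNTf2 that the acid substrate liberates gives the acyloxycarbenium ion 33, which the carbonyl oxygen of lactone D captures in a five-membered closure (ring E) to give the dioxycarbenium ion 34. The tertiary C18 hydroxyl then adds to C31 in a five-membered spiro closure (ring C); the closest precedent is the capture of acyloxonium ions by alcohols to give orthoesters. The whole change is an isomerisation in which the alkyne CH becomes the C29 methyl. At C28 only one configuration can be reached, because ring F must be cis-fused at C24–C33 and the O30 bridge must span C33 and C31 on the same face of ring D. At C31, O30 arrives on that face, so O34 takes the other face together with C19, which C20 fixes. The step needs Markovnikov oxygen attack at C28 twice, which the five-membered geometry of both closures enforces, and it needs the acid rather than a hydroxyl to attack the alkyne, which ring size ensures since O34 could reach C28 only through an eight-membered ring. If acyl transfer to the spiro γ-lactone comes first, the C33 hydroxyl can add back to C31 and the same cage should be reached.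

Step 18
Reactants: 35 bis-silyl chermebilaene B
Product: 36 chermebilaene B
Conditions: HF·pyridine, pyridine, THF, 0 °C → rt
Reagents that add atoms: none
Why: Fluoride-mediated cleavage of the secondary tert-butyldimethylsilyl and the tertiary triethylsilyl ether; excess pyridine keeps the medium close to neutral, so the orthoester, the acylated ketal and the lactones should survive, and no stereocentre is touched.

## Compound list

1 | (R)-(−)-carvone | CC1=CC[C@@H](C(C)=C)CC1=O | starting material
2 | (5R)-5-(2-hydroxypropan-2-yl)-2-methylcyclohex-2-en-1-one | CC1=CC[C@@H](C(C)(C)O)CC1=O | intermediate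
3 | (5R)-2-methyl-5-[2-(triethylsilyloxy)propan-2-yl]cyclohex-2-en-1-one | CC1=CC[C@@H](C(C)(C)O[Si](CC)(CC)CC)CC1=O | intermediate
4 | 2,2,2-trifluoroethyl formate | O=COCC(F)(F)F | starting material
5 | (Z)-hydroxymethylene ketone: enol of the C11 formyl derivative of 3 | CC1=CC[C@@H](C(C)(C)O[Si](CC)(CC)CC)/C(=C/O)C1=O | intermediate
6 | methyl acrylate | C=CC(=O)OC | starting material
7 | keto aldehyde ester: C11 carries formyl (cis to the C6 side chain) and 2-(methoxycarbonyl)ethyl (trans) | CC1=CC[C@@H](C(C)(C)O[Si](CC)(CC)CC)[C@](C=O)(CCC(=O)OC)C1=O | intermediate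
8 | hydroxy ester: C17 hydroxymethyl analogue of 7 | CC1=CC[C@@H](C(C)(C)O[Si](CC)(CC)CC)[C@](CO)(CCC(=O)OC)C1=O | intermediate
9 | enone spirolactone: ring A enone spiro-fused at C11 to δ-lactone B | CC1=CC[C@@H](C(C)(C)O[Si](CC)(CC)CC)[C@]2(CCC(=O)OC2)C1=O | intermediate
10 | allylic alcohol: C18 hydroxyl cis to C17 and to the C6 side chain | CC1=CC[C@@H](C(C)(C)O[Si](CC)(CC)CC)[C@]2(CCC(=O)OC2)[C@H]1O | intermediate
11 | syn epoxy alcohol: C2–C3 epoxide on the face of the C18 hydroxyl | C[C@]12O[C@H]1C[C@@H](C(C)(C)O[Si](CC)(CC)CC)[C@]3(CCC(=O)OC3)[C@H]2O | intermediate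
12 | C18 tert-butyldimethylsilyl ether of 11 | C[C@]12O[C@H]1C[C@@H](C(C)(C)O[Si](CC)(CC)CC)[C@]3(CCC(=O)OC3)[C@H]2O[Si](C)(C)C(C)(C)C | intermediate
13 | ring A/B ketone: C18 ketone, C3 OTBS and C2 methyl cis to each other and to the C6 side chain, C7 OTES | C[C@H]1[C@@H](O[Si](C)(C)C(C)(C)C)C[C@@H](C(C)(C)O[Si](CC)(CC)CC)[C@]2(CCC(=O)OC2)C1=O | intermediate
14 | ethyl 2-(bromomethyl)acrylate | C=C(CBr)C(=O)OCC | starting material
15 | hydroxy acrylate: Barbier adduct, C18 hydroxyl equatorial, C19 axial | C[C@H]1[C@@H](O[Si](C)(C)C(C)(C)C)C[C@@H](C(C)(C)O[Si](CC)(CC)CC)[C@]2(CCC(=O)OC2)[C@]1(O)CC(=C)C(=O)OCC | intermediate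
16 | spiro α-methylene γ-lactone (ring C as lactone, C20=C21) | C[C@H]1[C@@H](O[Si](C)(C)C(C)(C)C)C[C@@H](C(C)(C)O[Si](CC)(CC)CC)[C@]2(CCC(=O)OC2)[C@]13CC(=C)C(=O)O3 | intermediate
17 | methyl (E)-crotonate | C/C=C/C(=O)OC | starting material
18 | lithium enolate of the α-methyl spiro γ-lactone | C[C@H]1[C@@H](O[Si](C)(C)C(C)(C)C)C[C@@H](C(C)(C)O[Si](CC)(CC)CC)[C@]2(CCC(=O)OC2)[C@]13CC(C)=C([O-])O3.[Li+] | intermediate
19 | spirolactone methyl ester: C20 quaternary (methyl cis to C11, C22 cis to C2 on ring C), C22 methyl, C25 methyl ester | C[C@H]1[C@@H](O[Si](C)(C)C(C)(C)C)C[C@@H](C(C)(C)O[Si](CC)(CC)CC)[C@]2(CCC(=O)OC2)[C@]13C[C@](C)([C@@H](C)CC(=O)OC)C(=O)O3 | intermediate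
20 | pentapotassium salt: C14, C25 and C31 carboxylates, C17 and C18 alkoxides | C[C@H]1[C@@H](O[Si](C)(C)C(C)(C)C)C[C@@H](C(C)(C)O[Si](CC)(CC)CC)[C@](C[O-])(CCC(=O)[O-])[C@]1([O-])C[C@](C)([C@@H](C)CC(=O)[O-])C(=O)[O-].[K+].[K+].[K+].[K+].[K+] | intermediate
21 | persilylated triacid: three trimethylsilyl esters, C17 and C18 trimethylsilyl ethers | C[C@H]1[C@@H](O[Si](C)(C)C(C)(C)C)C[C@@H](C(C)(C)O[Si](CC)(CC)CC)[C@](CO[Si](C)(C)C)(CCC(=O)O[Si](C)(C)C)[C@]1(O[Si](C)(C)C)C[C@](C)([C@@H](C)CC(=O)O[Si](C)(C)C)C(=O)O[Si](C)(C)C | intermediate
22 | diacid: C25 and C31 acids, C18 OTMS, lactone B closed | C[C@H]1[C@@H](O[Si](C)(C)C(C)(C)C)C[C@@H](C(C)(C)O[Si](CC)(CC)CC)[C@]2(CCC(=O)OC2)[C@]1(O[Si](C)(C)C)C[C@](C)([C@@H](C)CC(=O)O)C(=O)O | intermediate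
23 | glutaric anhydride: C25–O–C31 anhydride, C21 and C23 methyls cis | C[C@H]1[C@@H](O[Si](C)(C)C(C)(C)C)C[C@@H](C(C)(C)O[Si](CC)(CC)CC)[C@]2(CCC(=O)OC2)[C@]1(O[Si](C)(C)C)C[C@]3(C)[C@@H](C)CC(=O)OC3=O | intermediate
24 | N-acyl oxazolidinone acid: imide at C25, free acid at C31 | C[C@H]1[C@@H](O[Si](C)(C)C(C)(C)C)C[C@@H](C(C)(C)O[Si](CC)(CC)CC)[C@]2(CCC(=O)OC2)[C@]1(O[Si](C)(C)C)C[C@](C)([C@@H](C)CC(=O)N3CCOC3=O)C(=O)O | intermediate
25 | 3-(trimethylsilyl)propynal | C[Si](C)(C)C#CC=O | starting material
26 | bis-silyl aldol adduct: C33 OTMS and C31 trimethylsilyl ester | C[C@H]1[C@@H](O[Si](C)(C)C(C)(C)C)C[C@@H](C(C)(C)O[Si](CC)(CC)CC)[C@]2(CCC(=O)OC2)[C@]1(O[Si](C)(C)C)C[C@](C)([C@@H](C)[C@H]([C@H](O[Si](C)(C)C)C#C[Si](C)(C)C)C(=O)N3CCOC3=O)C(=O)O[Si](C)(C)C | intermediate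
27 | anti aldol hydroxy imide acid: C33 hydroxyl, C25 imide, C31 acid | C[C@H]1[C@@H](O[Si](C)(C)C(C)(C)C)C[C@@H](C(C)(C)O[Si](CC)(CC)CC)[C@]2(CCC(=O)OC2)[C@]1(O[Si](C)(C)C)C[C@](C)([C@@H](C)[C@H]([C@H](O)C#C[Si](C)(C)C)C(=O)N3CCOC3=O)C(=O)O | intermediate
28 | hydroxy diacid: C25 and C31 acids, C33 hydroxyl | C[C@H]1[C@@H](O[Si](C)(C)C(C)(C)C)C[C@@H](C(C)(C)O[Si](CC)(CC)CC)[C@]2(CCC(=O)OC2)[C@]1(O[Si](C)(C)C)C[C@](C)([C@@H](C)[C@H]([C@H](O)C#C[Si](C)(C)C)C(O)=O)C(=O)O | intermediate
29 | hydroxy anhydride: C25–O–C31 anhydride with the C33 carbinol on C24 | C[C@H]1[C@@H](O[Si](C)(C)C(C)(C)C)C[C@@H](C(C)(C)O[Si](CC)(CC)CC)[C@]2(CCC(=O)OC2)[C@]1(O[Si](C)(C)C)C[C@]3(C)[C@@H](C)[C@H]([C@H](O)C#C[Si](C)(C)C)C(=O)OC3=O | intermediate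
30 | δ-lactone acid: ring D closed, all-cis C21/C23/C25/C28, C18 OTMS, C-silyl alkyne | C[C@H]1[C@@H](O[Si](C)(C)C(C)(C)C)C[C@@H](C(C)(C)O[Si](CC)(CC)CC)[C@]2(CCC(=O)OC2)[C@]1(O[Si](C)(C)C)C[C@]3(C)[C@@H](C)[C@@H](C(O)=O)[C@@H](C#C[Si](C)(C)C)OC3=O | intermediate
31 | hydroxy δ-lactone alkynoic acid (free C18 hydroxyl, free C25 acid, ethynyl on C33) | C[C@H]1[C@@H](O[Si](C)(C)C(C)(C)C)C[C@@H](C(C)(C)O[Si](CC)(CC)CC)[C@]2(CCC(=O)OC2)[C@]1(O)C[C@]3(C)[C@@H](C)[C@@H](C(O)=O)[C@@H](C#C)OC3=O | intermediate
32 | enol lactone: ring F closed, exocyclic C28=C29 | C[C@H]1[C@@H](O[Si](C)(C)C(C)(C)C)C[C@@H](C(C)(C)O[Si](CC)(CC)CC)[C@]2(CCC(=O)OC2)[C@]1(O)C[C@]3(C)[C@@H](C)[C@H]4C(=O)OC(=C)[C@H]4OC3=O | intermediate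
33 | acyloxycarbenium triflimide (cation at C28) | C[C@H]1[C@@H](O[Si](C)(C)C(C)(C)C)C[C@@H](C(C)(C)O[Si](CC)(CC)CC)[C@]2(CCC(=O)OC2)[C@]1(O)C[C@]3(C)[C@@H](C)[C@H]4C(=O)O[C+](C)[C@H]4OC3=O.O=S(=O)([N-]S(=O)(=O)C(F)(F)F)C(F)(F)F | intermediate
34 | dioxycarbenium triflimide (rings F and E closed, cation at C31) | C[C@H]1[C@@H](O[Si](C)(C)C(C)(C)C)C[C@@H](C(C)(C)O[Si](CC)(CC)CC)[C@]2(CCC(=O)OC2)[C@]1(O)C[C@]5(C)[C@@H](C)[C@H]3C(=O)O[C@@]4(C)O[C+]5O[C@@H]34.O=S(=O)([N-]S(=O)(=O)C(F)(F)F)C(F)(F)F | intermediate
35 | bis-silyl chermebilaene B (C3 OTBS, C7 OTES) | C[C@H]1[C@@H](O[Si](C)(C)C(C)(C)C)C[C@@H](C(C)(C)O[Si](CC)(CC)CC)[C@]2(CCC(=O)OC2)[C@]12C[C@]1(C)[C@@H](C)[C@H]3C(=O)O[C@@]4(C)O[C@@]1(O[C@@H]34)O2 | intermediate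
36 | chermebilaene B | C[C@H]1[C@@H](O)C[C@@H](C(C)(C)O)[C@]2(CCC(=O)OC2)[C@]12C[C@]1(C)[C@@H](C)[C@H]3C(=O)O[C@@]4(C)O[C@@]1(O[C@@H]34)O2 | target

## Step count and least certain steps

Total step count: 18. Longest linear sequence: 18 steps, from 1 to 36; compounds 4, 6, 14, 17 and 25 are bought.

**Step 17 (key step, proposed new method).**
- *What may go wrong:* the cascade may stop at the enol lactone stage; the cations may be intercepted by traces of water, which ends in a methyl ketone; acyl transfer from O32 to O34 may come before cyclisation; the triflimide acid may cleave the tertiary silyl ether.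
- *Fallback (known chemistry), from 31 back to 35:* the alkyne is first hydrated on purpose (Ph3PAuNTf2, 2 mol%, wet dioxane) to the C28 methyl ketone acid F1, which exists in equilibrium with its cyclic hydroxy lactone form. F1 is then closed by acid-catalysed dehydrative ketal and orthoester formation (CSA, 4 Å MS, CH2Cl2), and the route is rejoined at 35.

**Step 11.**
- *What may go wrong:* incomplete acyl–oxygen cleavage of the hindered spirolactone; loss of the tertiary silyl ether on work-up followed by return to the γ-lactone.
- *Fallback, from 13 back to 22:* the γ-lactone is never formed. Ketone 13 is allylated with allyl 2-(bromomethyl)acrylate under aqueous Barbier conditions (Zn, THF/sat. aq. NH4Cl, 0 °C), which stop at the hydroxy allyl ester F2. O34 is silylated (TMSOTf, 2,6-lutidine) to give F3. Reductive Michael addition (LiBH(s-Bu)3, then allyl (E)-crotonate) gives the diallyl ester F4. Both allyl esters are removed with Pd(PPh3)4 and morpholine to give 22. The cost is that C20 is set on an open chain, so facial control is expected to be lower and diastereomers may have to be separated.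

**Step 10.**
- *What may go wrong:* slow addition of the borane-complexed enolate, with proton transfer instead; poor facial selectivity at C20; leakage through an open transition state at C22.
- *Fallback, from 16 back to 22:* reduction of 16 and silylation (LiBH(s-Bu)3, then TMSCl) give the silyl ketene acetal F5. Iridium-catalysed branched-selective allylic alkylation ([Ir(cod)Cl]2, a phosphoramidite ligand, (E)-but-2-enyl methyl carbonate, CsF) sets C22 under catalyst control and gives the allyl lactone F6. Hydroboration and oxidation (9-BBN, then NaBO3) give the primary alcohol F7. Oxidation (TEMPO, PhI(OAc)2, then NaClO2) gives the lactone acid F8. Under the conditions of step 11, F8 gives 22.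

**Step 13.**
- *What may go wrong:* slow soft enolisation of the β-branched imide; poor facial selectivity at C24; syn/anti leakage through retro-aldol equilibration.
- *Fallback, from 22 directly to 30:* anhydride 23 is isolated (DCC) and used itself as the aldol donor (ZnCl2, i-Pr2NEt, CH2Cl2, with 25). The cyclic enolate is attacked trans to the C23 methyl and through a chair transition state, and the aldolate opens the anhydride at C31. Steps 12 to 15 are replaced; no new compound is made. This aldol–lactonisation is less precedented for a saturated glutaric anhydride.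

**Step 8.**
- *What may go wrong:* migration of C11 instead of hydrogen (ring contraction); proton loss from the C2 cation; enol silylation and epimerisation of the axial C2 methyl.
- *Fallback, from 11 back to 13:* reductive epoxide opening by trivalent titanium (Cp2TiCl2, Mn, collidine hydrochloride, 1,4-cyclohexadiene) gives the 1,3-diol F9, with hydrogen delivered to the C2 radical anti to both oxygens. Selective silylation of the less hindered C3 hydroxyl (TBSCl, imidazole) gives F10. Dess–Martin oxidation of the C18 hydroxyl gives 13.

**Step 16.**
- *What may go wrong:* partial loss of the tertiary triethylsilyl ether; acyl transfer to the freed C18 hydroxyl under fluoride.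
- *Fallback, from 30 to 36:* all silyl groups are removed at once (TBAF in excess, AcOH, THF, rt) to give the fully deprotected hydroxy δ-lactone alkynoic acid F11. F11 is submitted directly to Ph3PAuNTf2, so that the cascade gives 36 and step 18 is not needed.

## Further compounds

F1 | step 17 | C28 methyl ketone acid (hydration product of 31) | C[C@H]1[C@@H](O[Si](C)(C)C(C)(C)C)C[C@@H](C(C)(C)O[Si](CC)(CC)CC)[C@]2(CCC(=O)OC2)[C@]1(O)C[C@]3(C)[C@@H](C)[C@@H](C(O)=O)[C@@H](C(C)=O)OC3=O
F2 | step 11 | hydroxy allyl ester (Barbier adduct of 13 with allyl 2-(bromomethyl)acrylate) | C[C@H]1[C@@H](O[Si](C)(C)C(C)(C)C)C[C@@H](C(C)(C)O[Si](CC)(CC)CC)[C@]2(CCC(=O)OC2)[C@]1(O)CC(=C)C(=O)OCC=C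
F3 | step 11 | C18 trimethylsilyl ether of F2 | C[C@H]1[C@@H](O[Si](C)(C)C(C)(C)C)C[C@@H](C(C)(C)O[Si](CC)(CC)CC)[C@]2(CCC(=O)OC2)[C@]1(O[Si](C)(C)C)CC(=C)C(=O)OCC=C
F4 | step 11 | diallyl ester of 22 | C[C@H]1[C@@H](O[Si](C)(C)C(C)(C)C)C[C@@H](C(C)(C)O[Si](CC)(CC)CC)[C@]2(CCC(=O)OC2)[C@]1(O[Si](C)(C)C)C[C@](C)([C@@H](C)CC(=O)OCC=C)C(=O)OCC=C
F5 | step 10 | trimethylsilyl ketene acetal of the α-methyl spirolactone | C[C@H]1[C@@H](O[Si](C)(C)C(C)(C)C)C[C@@H](C(C)(C)O[Si](CC)(CC)CC)[C@]2(CCC(=O)OC2)[C@]13CC(C)=C(O[Si](C)(C)C)O3
F6 | step 10 | branched allyl spirolactone (C22 bearing methyl and vinyl) | C[C@H]1[C@@H](O[Si](C)(C)C(C)(C)C)C[C@@H](C(C)(C)O[Si](CC)(CC)CC)[C@]2(CCC(=O)OC2)[C@]13C[C@](C)([C@@H](C)C=C)C(=O)O3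
F7 | step 10 | primary alcohol (C25 hydroxyl) from F6 | C[C@H]1[C@@H](O[Si](C)(C)C(C)(C)C)C[C@@H](C(C)(C)O[Si](CC)(CC)CC)[C@]2(CCC(=O)OC2)[C@]13C[C@](C)([C@@H](C)CCO)C(=O)O3
F8 | step 10 | spirolactone acid (C25 acid) | C[C@H]1[C@@H](O[Si](C)(C)C(C)(C)C)C[C@@H](C(C)(C)O[Si](CC)(CC)CC)[C@]2(CCC(=O)OC2)[C@]13C[C@](C)([C@@H](C)CC(=O)O)C(=O)O3
F0 | step 13 | none | none
F9 | step 8 | 1,3-diol (C3 and C18 hydroxyls, C2 methyl cis to both) | C[C@H]1[C@@H](O)C[C@@H](C(C)(C)O[Si](CC)(CC)CC)[C@]2(CCC(=O)OC2)[C@H]1O
F10 | step 8 | C3 tert-butyldimethylsilyl ether of F9 | C[C@H]1[C@@H](O[Si](C)(C)C(C)(C)C)C[C@@H](C(C)(C)O[Si](CC)(CC)CC)[C@]2(CCC(=O)OC2)[C@H]1O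
F11 | step 16 | fully desilylated hydroxy δ-lactone alkynoic acid | C[C@H]1[C@@H](O)C[C@@H](C(C)(C)O)[C@]2(CCC(=O)OC2)[C@]1(O)C[C@]3(C)[C@@H](C)[C@@H](C(O)=O)[C@@H](C#C)OC3=O
A1 | alternative 1 | ring A/B/C bis-spirolactone C3 ketone | C[C@H]1C(=O)C[C@@H](C(C)(C)O[Si](CC)(CC)CC)[C@]2(CCC(=O)OC2)[C@]12C[C@](C)([C@@H](C)C#C[Si](C)(C)C)C(=O)O2
A2 | alternative 2 | ring A/B/C spiro γ-lactone | C[C@H]1[C@@H](O[Si](C)(C)C(C)(C)C)C[C@@H](C(C)(C)O[Si](CC)(CC)CC)[C@]2(CCC(=O)OC2)[C@]12C[C@](C)([C@@H](C)C#C[Si](C)(C)C)C(=O)O2
A3 | alternative 3 | silyl orthoester dihydropyran adduct | C[C@H]1[C@@H](O[Si](C)(C)C(C)(C)C)C[C@@H](C(C)(C)O[Si](CC)(CC)CC)[C@]2(CCC(=O)OC2)[C@]12C[C@]3(C)[C@@H](C)C(C(=O)OC)=C(C(C)(OC)OC)O[C@]3(O[Si](CC)(CC)CC)O2
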